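**Plan**

1. Retrosynthetic cuts, in order: C5=C6 (ring-closing metathesis, last step); C7–C8 plus the lactone C–O (Ni/Cr coupling of an enol triflate with acrolein, then lactonisation); C8–C9 (acylation of an alkylzinc); finally C1–C10 and C11–C12 of the cyclohexane together in one [4+2] step.
2. Enabling feature: the six-membered ring C1–C10–C11–C12–C13–C14 carries its oxygen on C14 next to quaternary C1, so it maps onto a 2-silyloxydiene C12=C13–C14(OSi)=C1 plus a C10=C11 dienophile. The oxygen on C2 and the C9 methylene sit on the adjacent ring atoms C1 and C10, trans to each other, so a temporary O(C2)–Si–O–C9 silaketal (seven-membered ring) can tether the partners.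
3. Forward order: aldol (C2) → vinyl ketone → silaketal with a γ-hydroxy vinyl sulfone → silyloxydiene → intramolecular Diels–Alder reaction (cyclohexene plus temporary ring) → sulfone used to bring in C20, then expelled to place C11=C12 → C14 alcohol and acetate → silaketal opened, directed epoxidation → C8 unit → butenolide with C7 → ten-membered ring.
4. Stereochemistry: C2 from the oxazolidinone auxiliary; C1 and C10 from C2 through the tether and allylic 1,3-strain in the cycloaddition; C14 and C7 by reagent control (oxazaborolidine; chiral ligand on chromium); C11/C12 by epoxidation directed from the C9 hydroxyl; C5=C6 geometry by the ring.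

Key step: step 8

Remark on numbering: C1 is the quaternary ring-fusion carbon (CH3), C2 the butanoyloxy carbon, C3 and C4 the CH2 groups, C5(CH3)=C6 the ring olefin, C7 the lactone CH–O, C8 the butenolide β-carbon, C9 the CH2 on C10, C10 the ring-fusion CH, C11(CH3)–C12 the epoxide, C13 the ring CH2, C14 the acetoxy carbon, C20 the methyl on C11.

Remark on stereochemistry: the configuration at the sulfone-bearing carbon C11 of 16 and 17 is left open, because this centre becomes sp2 in step 11.

Remark on starting materials: compounds 1, 3, 8, 9, 28 and 34 are taken as commercial.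

**Route**

Step 1
Reactants: 1 4-methylpent-4-en-1-ol
Product: 2 4-methylpent-4-enal
Conditions: TEMPO (cat.), PhI(OAc)2, CH2Cl2, 25 °C
Reagents that add atoms: none
Why: Oxoammonium (TEMPO) oxidation of a primary alcohol stops at the aldehyde and leaves the 1,1-disubstituted olefin untouched.

Step 2
Reactants: 3 (R)-4-benzyl-3-propanoyl-1,3-oxazolidin-2-one; 2 4-methylpent-4-enal
Product: 5 (R)-4-benzyl-3-[(2R,3S)-3-hydroxy-2,6-dimethylhept-6-enoyl]-1,3-oxazolidin-2-one, via Z-boron enolate 4 (not isolated)
Conditions: n-Bu2BOTf, Et3N, CH2Cl2, -78 to 0 °C; then 2, -78 to 0 °C; pH 7 buffer, MeOH, H2O2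
Reagents that add atoms: di-n-butylboron triflate, CCCCB(CCCC)OS(=O)(=O)C(F)(F)F (boron stays only in 4)
Why: Evans syn-aldol reaction in which the Z-boron enolate adds through a closed chair transition state on the enolate face away from the benzyl group, setting the carbinol centre (future C2) as S; the neighbouring methyl-bearing centre is erased in step 7.

Step 3
Reactants: 5 aldol adduct
Product: 6 (2R,3S)-3-hydroxy-N-methoxy-N,2,6-trimethylhept-6-enamide
Conditions: MeNH(OMe)·HCl, AlMe3, CH2Cl2, -20 to 0 °C
Reagents that add atoms: N,O-dimethylhydroxylamine hydrochloride, CNOC.Cl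
Why: Aluminium-amide aminolysis (Weinreb amide formation) cleaves the imide at the exocyclic carbonyl, releases the auxiliary and tolerates the free β-hydroxyl.

Step 4
Reactants: 6 Weinreb amide
Product: 7 (4R,5S)-5-hydroxy-4,8-dimethylnona-1,8-dien-3-one
Conditions: CH2=CHMgBr (3 equiv), THF, -78 to 0 °C; inverse quench into cold aq. HCl
Reagents that add atoms: vinylmagnesium bromide, C=C[Mg]Br
Why: Grignard addition to a Weinreb amide stops at the ketone through the chelated tetrahedral intermediate, the hydroxyl being carried as its magnesium alkoxide; the cold acidic quench prevents conjugate addition of the released amine to the enone.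

Step 5
Reactants: 8 phenyl vinyl sulfone; 9 prop-2-en-1-ol
Product: 10 (E)-3-(phenylsulfonyl)prop-2-en-1-ol
Conditions: second-generation Grubbs catalyst (5 mol %), CH2Cl2, 40 °C
Reagents that add atoms: none
Why: Olefin cross-metathesis between an electron-poor vinyl sulfone and an allylic alcohol is E-selective and gives the γ-hydroxy vinyl sulfone directly.

Step 6
Reactants: 10 (E)-3-(phenylsulfonyl)prop-2-en-1-ol; 7 hydroxy enone
Product: 12 (4R,5S)-5-({di-tert-butyl[(E)-3-(phenylsulfonyl)prop-2-enyloxy]silyl}oxy)-4,8-dimethylnona-1,8-dien-3-one, via alkoxysilyl triflate 11 (not isolated)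
Conditions: 10, t-Bu2Si(OTf)2, 2,6-lutidine, CH2Cl2, -78 °C; then 7, -78 to 25 °C
Reagents that add atoms: di-tert-butylsilyl bis(trifluoromethanesulfonate), CC(C)(C)[Si](OS(=O)(=O)C(F)(F)F)(OS(=O)(=O)C(F)(F)F)C(C)(C)C
Why: Stepwise silylation (unsymmetrical silaketal formation) in which the primary allylic alcohol takes the first Si–OTf bond and the hindered mono-triflate then silylates the secondary aldol hydroxyl; this order keeps the silyl triflate from closing onto the ketone of 7.

Step 7
Reactants: 12 silaketal ketone
Product: 13 (3Z,5S)-3-[(tert-butyldimethylsilyl)oxy]-5-({di-tert-butyl[(E)-3-(phenylsulfonyl)prop-2-enyloxy]silyl}oxy)-4,8-dimethylnona-1,3,8-triene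
Conditions: TBSOTf, Et3N, CH2Cl2, -78 to 0 °C
Reagents that add atoms: tert-butyldimethylsilyl triflate, CC(C)(C)[Si](C)(C)OS(=O)(=O)C(F)(F)F
Why: Soft enolisation (silyl triflate and amine) at the only α-CH gives the 2-silyloxydiene; the branched C2 substituent should end up cis to the silyloxy group to avoid allylic strain with the coplanar vinyl group, and the old α-methyl stereocentre disappears.

Step 8
Reactants: 13 silicon-tethered triene
Product: 14 trans-fused cyclohexene/1,3-dioxa-2-silepane adduct (TBS enol ether C13=C14; CH3 on C1 cis to CH2-9; phenylsulfonyl on C11 cis to H on C10)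
Conditions: toluene (5 mM), BHT (cat.), base-washed sealed vessel, 150 °C
Reagents that add atoms: none
Why: Thermal suprafacial [4+2] cycloaddition of the electron-rich 2-silyloxydiene C12=C13–C14(OTBS)=C1 with the tethered (E)-vinyl sulfone C10=C11, forming C1–C10 and C11–C12 together; the closest known type is the silicon-tethered intramolecular Diels–Alder reaction of a 1,3,10-undecatriene. The cyclohexene closes by the cycloaddition itself, and the seven-membered 1,3-dioxa-2-silepane closes as a fused ring because the O–Si–O tether joins the diene terminus C1 (through C2) to the dienophile carbon C10 (through C9) that it bonds to. Regiochemistry is electronically matched, since the nucleophilic terminus C1 meets the β-carbon C10 of the vinyl sulfone, and the tether length allows only this fused mode. C1 is set relative to C2 by allylic 1,3-strain: the hydrogen on C2 eclipses the enol double bond toward the OTBS group, so the tether oxygen and the dienophile lie on one face and the C3 chain on the other. C10 (and the transient C11) follow from the E-dienophile geometry and the exo-tether, endo-sulfonyl transition state, which keeps CH2-9 away from the C14–OTBS group and gives the trans ring fusion. The step needs this facial and exo-tether selectivity and a rate above that of the 1,5-hydrogen shift of the diene; the gem-dialkyl effect of the di-tert-butylsilyl group and the sulfone activation are there to secure it.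

Step 9
Reactants: 14 Diels–Alder adduct
Product: 16 C11-methylated sulfone, via lithiated sulfone 15 (not isolated)
Conditions: n-BuLi, THF, -78 °C; MeI, -78 to 0 °C
Reagents that add atoms: iodomethane, CI; n-butyllithium, [Li]CCCC (lithium stays only in 15)
Why: Deprotonation α to the sulfone and C-methylation of the tertiary sulfonyl carbanion bring in C20; no leaving group sits β to the carbanion, and the configuration formed is irrelevant because the centre is removed in step 11.

Step 10
Reactants: 16 methylated sulfone
Product: 17 γ-sulfonyl enone (C12=C13–C14=O)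
Conditions: Pd(OAc)2 (1.1 equiv), MeCN, 40 °C
Reagents that add atoms: none
Why: Saegusa oxidation, in which the palladium enolate from the silyl enol ether can only undergo β-hydride elimination toward C12 because C1 is quaternary.

Step 11
Reactants: 17 γ-sulfonyl enone
Product: 19 β,γ-unsaturated ketone (C11=C12; C14=O), via samarium dienolate 18 (not isolated)
Conditions: SmI2 (2.5 equiv), THF–MeOH, -78 °C
Reagents that add atoms: samarium diiodide, I[Sm]I (samarium stays only in 18)
Why: Two-electron reduction of the enone expels the γ-sulfinate (vinylogous reductive desulfonylation, as known for γ-acyloxy and γ-alkoxy enones) to a dienolate that is protonated kinetically at the α-carbon C13, which places the olefin at C11=C12.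

Step 12
Reactants: 19 β,γ-unsaturated ketone
Product: 20 C14 α-alcohol (14R)
Conditions: (S)-2-methyl-CBS-oxazaborolidine (0.5 equiv), catecholborane, toluene, -78 °C
Reagents that add atoms: none
Why: Corey–Bakshi–Shibata reduction in which quaternary C1 is the large and CH2-13 the small substituent, so the (S)-catalyst delivers hydride to the face bearing the C1 methyl group and sets C14 as R by reagent control; catecholborane spares the olefins.

Step 13
Reactants: 20 alcohol
Product: 21 C14 acetate
Conditions: Ac2O, DMAP, pyridine, 25 °C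
Reagents that add atoms: acetic anhydride, CC(=O)OC(C)=O
Why: DMAP-catalysed acylation of the hindered secondary alcohol installs the C14 acetate and removes a hydroxyl that would otherwise direct the later epoxidation to the wrong face.

Step 14
Reactants: 21 acetate
Product: 22 C9 primary alcohol with di-tert-butylfluorosilyl ether on the C2 oxygen
Conditions: BF3·SMe2, CH2Cl2, -40 to 0 °C; aq. NaHCO3
Reagents that add atoms: boron trifluoride–dimethyl sulfide, C[S+](C)[B-](F)(F)F
Why: Lewis-acid opening of the cyclic di-tert-butylsilylene acetal takes place at the less hindered primary Si–O bond with fluoride transfer to silicon, which frees the C9 hydroxyl and leaves the C2 oxygen protected.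

Step 15
Reactants: 22 homoallylic alcohol
Product: 23 11,12-epoxide (11S,12R)
Conditions: VO(acac)2 (5 mol %), t-BuOOH, CH2Cl2, 0 to 25 °C
Reagents that add atoms: tert-butyl hydroperoxide, CC(C)(C)OO
Why: Vanadium-catalysed hydroxyl-directed epoxidation, in which the CH2OH group on C10 delivers oxygen to the face of C11=C12 on which it sits (cis to the C1 methyl), setting C11 and C12 and leaving the undirected isopropenyl group untouched.

Step 16
Reactants: 23 epoxy alcohol
Product: 25 primary iodide, via primary triflate 24 (not isolated)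
Conditions: Tf2O, 2,6-lutidine, CH2Cl2, -78 °C; then n-Bu4NI, -78 to 0 °C
Reagents that add atoms: tetrabutylammonium iodide, CCCC[N+](CCCC)(CCCC)CCCC.[I-]; triflic anhydride, FC(F)(F)S(=O)(=O)OS(=O)(=O)C(F)(F)F (triflyl group stays only in 24)
Why: The only free hydroxyl is triflated at low temperature and displaced in the flask by iodide (SN2 at the primary carbon), conditions that spare the epoxide and the fluorosilyl ether.

Step 17
Reactants: 25 iodide
Product: 27 C2 butanoate, via free C2 alcohol 26 (not isolated)
Conditions: n-Bu4NF, AcOH, THF, 0 °C; then (n-PrCO)2O, Et3N, DMAP, 0 to 25 °C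
Reagents that add atoms: butanoic anhydride, CCCC(=O)OC(=O)CCC
Why: Buffered fluoride removes the fluorosilyl group without forming an alkoxide (no acetyl migration from C14, no acid-promoted attack of the C2 hydroxyl on the epoxide), and the freed alcohol is acylated at once.

Step 18
Reactants: 28 3-methoxy-2-methyl-3-oxopropanoic acid
Product: 29 methyl 3-chloro-2-methyl-3-oxopropanoate
Conditions: (COCl)2, DMF (cat.), CH2Cl2, 0 to 25 °C
Reagents that add atoms: oxalyl chloride, ClC(=O)C(Cl)=O
Why: Standard conversion of a malonic half ester into its acid chloride.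

Step 19
Reactants: 27 iodide; 29 acid chloride
Product: 31 β-keto ester (C9H2–C8(=O)–CH(CH3)–CO2CH3), via alkylzinc iodide 30 (not isolated)
Conditions: Zn, LiCl, THF, 25 °C; then 29, Pd(PPh3)4 (5 mol %), 0 to 25 °C
Reagents that add atoms: zinc, [Zn] (zinc stays only in 30)
Why: Zinc insertion into the primary iodide gives an alkylzinc reagent that tolerates esters and the epoxide (its oxygen is γ to zinc, so no β-elimination) and is acylated under palladium catalysis (Negishi acylation), forming C8–C9.

Step 20
Reactants: 31 β-keto ester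
Product: 33 Z enol triflate (triflate cis to the ester), via sodium enolate 32 (not isolated)
Conditions: NaH, THF, 0 °C; PhNTf2, 0 to 25 °C
Reagents that add atoms: N-phenylbis(trifluoromethanesulfonimide), FC(F)(F)S(=O)(=O)N(c1ccccc1)S(=O)(=O)C(F)(F)F; sodium hydride, [Na+].[H-] (sodium stays only in 32)
Why: O-triflation of the chelated sodium enolate of the β-keto ester gives the Z enol triflate, the geometry needed for lactonisation in step 21.

Step 21
Reactants: 33 enol triflate; 34 acrolein
Product: 36 5-vinylbutenolide (7R), via chromium alkoxide 35 (not isolated)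
Conditions: CrCl2, NiCl2 (cat.), Et3N, (S)-N-{2-[4-(propan-2-yl)-4,5-dihydro-1,3-oxazol-2-yl]-6-methylphenyl}methanesulfonamide, THF, 25 °C; aq. work-up, then PPTS (cat.), CH2Cl2
Reagents that add atoms: chromium dichloride, Cl[Cr]Cl (chromium stays only in 35)
Why: Nozaki–Hiyama–Kishi reaction in which zerovalent nickel inserts into the enol triflate, the alkenyl group passes to chromium and adds 1,2 to acrolein, the chiral sulfonamide ligand on trivalent chromium being proposed to direct attack to the Si face to set C7 as R, after which the cis γ-hydroxy ester lactonises.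

Step 22
Reactants: 36 diene
Product: 37 target compound CNP0220791.1
Conditions: second-generation Hoveyda–Grubbs catalyst (10 mol %), toluene (1 mM), 80 °C
Reagents that add atoms: none
Why: Ring-closing metathesis of the vinyl and isopropenyl groups closes the ten-membered ring with loss of ethene; the medium ring should favour the Z (ring-cis) trisubstituted olefin, and the butenolide olefin is too hindered and electron-poor to take part.

**Compound list**

1 | 4-methylpent-4-en-1-ol | CC(=C)CCCO | starting material
2 | 4-methylpent-4-enal | CC(=C)CCC=O | intermediate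
3 | (R)-4-benzyl-3-propanoyl-1,3-oxazolidin-2-one | CCC(=O)N1[C@H](Cc2ccccc2)COC1=O | starting material
4 | Z-di-n-butylboron enolate of 3 | C/C=C(\OB(CCCC)CCCC)N1[C@H](Cc2ccccc2)COC1=O | intermediate (not isolated)
5 | (R)-4-benzyl-3-[(2R,3S)-3-hydroxy-2,6-dimethylhept-6-enoyl]-1,3-oxazolidin-2-one | CC(=C)CC[C@H](O)[C@@H](C)C(=O)N1[C@H](Cc2ccccc2)COC1=O | intermediate
6 | (2R,3S)-3-hydroxy-N-methoxy-N,2,6-trimethylhept-6-enamide | CC(=C)CC[C@H](O)[C@@H](C)C(=O)N(C)OC | intermediate
7 | (4R,5S)-5-hydroxy-4,8-dimethylnona-1,8-dien-3-one | CC(=C)CC[C@H](O)[C@@H](C)C(=O)C=C | intermediate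
8 | phenyl vinyl sulfone | C=CS(=O)(=O)c1ccccc1 | starting material
9 | prop-2-en-1-ol | C=CCO | starting material
10 | (E)-3-(phenylsulfonyl)prop-2-en-1-ol | OC/C=C/S(=O)(=O)c1ccccc1 | intermediate
11 | di-tert-butyl[(E)-3-(phenylsulfonyl)prop-2-enyloxy]silyl triflate | CC(C)(C)[Si](OC/C=C/S(=O)(=O)c1ccccc1)(OS(=O)(=O)C(F)(F)F)C(C)(C)C | intermediate (not isolated)
12 | (4R,5S)-5-({di-tert-butyl[(E)-3-(phenylsulfonyl)prop-2-enyloxy]silyl}oxy)-4,8-dimethylnona-1,8-dien-3-one | CC(=C)CC[C@H](O[Si](C(C)(C)C)(C(C)(C)C)OC/C=C/S(=O)(=O)c1ccccc1)[C@@H](C)C(=O)C=C | intermediate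
13 | (3Z,5S)-3-[(tert-butyldimethylsilyl)oxy]-5-({di-tert-butyl[(E)-3-(phenylsulfonyl)prop-2-enyloxy]silyl}oxy)-4,8-dimethylnona-1,3,8-triene | CC(=C)CC[C@H](O[Si](C(C)(C)C)(C(C)(C)C)OC/C=C/S(=O)(=O)c1ccccc1)/C(C)=C(\O[Si](C)(C)C(C)(C)C)C=C | intermediate
14 | Diels–Alder adduct: cyclohexene trans-fused to the di-tert-butyl-1,3-dioxa-2-silepane; TBS enol ether C13=C14; 3-methylbut-3-enyl on C2; phenylsulfonyl on C11 | CC(=C)CC[C@@H]1O[Si](C(C)(C)C)(C(C)(C)C)OC[C@@H]2[C@@H](S(=O)(=O)c3ccccc3)CC=C(O[Si](C)(C)C(C)(C)C)[C@@]12C | intermediate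
15 | C11-lithiated sulfone of 14 | CC(=C)CC[C@@H]1O[Si](C(C)(C)C)(C(C)(C)C)OC[C@@H]2C([Li])(S(=O)(=O)c3ccccc3)CC=C(O[Si](C)(C)C(C)(C)C)[C@@]12C | intermediate (not isolated)
16 | C11-methyl C11-phenylsulfonyl adduct (C11 configuration open) | CC(=C)CC[C@@H]1O[Si](C(C)(C)C)(C(C)(C)C)OC[C@@H]2C(C)(S(=O)(=O)c3ccccc3)CC=C(O[Si](C)(C)C(C)(C)C)[C@@]12C | intermediate
17 | γ-sulfonyl enone (C12=C13–C14=O; C11 configuration open) | CC(=C)CC[C@@H]1O[Si](C(C)(C)C)(C(C)(C)C)OC[C@@H]2C(C)(S(=O)(=O)c3ccccc3)C=CC(=O)[C@@]12C | intermediate
18 | samarium dienolate (C14(OSm)=C13–C12=C11) | CC(=C)CC[C@@H]1O[Si](C(C)(C)C)(C(C)(C)C)OC[C@@H]2C(C)=CC=C(O[Sm](I)I)[C@@]12C | intermediate (not isolated)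
19 | β,γ-unsaturated ketone (C11=C12; C14=O) | CC(=C)CC[C@@H]1O[Si](C(C)(C)C)(C(C)(C)C)OC[C@@H]2C(C)=CCC(=O)[C@@]12C | intermediate
20 | (14R)-alcohol (hydroxyl trans to the C1 methyl) | CC(=C)CC[C@@H]1O[Si](C(C)(C)C)(C(C)(C)C)OC[C@@H]2C(C)=CC[C@@H](O)[C@@]12C | intermediate
21 | C14 acetate | CC(=C)CC[C@@H]1O[Si](C(C)(C)C)(C(C)(C)C)OC[C@@H]2C(C)=CC[C@@H](OC(C)=O)[C@@]12C | intermediate
22 | monocyclic cyclohexene: C9 hydroxymethyl on C10; di-tert-butylfluorosilyl ether on the C2 oxygen; C14 acetate | CC(=C)CC[C@H](O[Si](F)(C(C)(C)C)C(C)(C)C)[C@@]1(C)[C@H](CO)C(C)=CC[C@H]1OC(C)=O | intermediate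
23 | (11S,12R)-epoxide of 22 (epoxide cis to the C1 methyl and to CH2-9) | CC(=C)CC[C@H](O[Si](F)(C(C)(C)C)C(C)(C)C)[C@@]1(C)[C@H](CO)[C@]2(C)O[C@@H]2C[C@H]1OC(C)=O | intermediate
24 | C9 primary triflate | CC(=C)CC[C@H](O[Si](F)(C(C)(C)C)C(C)(C)C)[C@@]1(C)[C@H](COS(=O)(=O)C(F)(F)F)[C@]2(C)O[C@@H]2C[C@H]1OC(C)=O | intermediate (not isolated)
25 | C9 primary iodide | CC(=C)CC[C@H](O[Si](F)(C(C)(C)C)C(C)(C)C)[C@@]1(C)[C@H](CI)[C@]2(C)O[C@@H]2C[C@H]1OC(C)=O | intermediate
26 | C2 alcohol of the iodide | CC(=C)CC[C@H](O)[C@@]1(C)[C@H](CI)[C@]2(C)O[C@@H]2C[C@H]1OC(C)=O | intermediate (not isolated)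
27 | C2 butanoate iodide | CCCC(=O)O[C@@H](CCC(C)=C)[C@@]1(C)[C@H](CI)[C@]2(C)O[C@@H]2C[C@H]1OC(C)=O | intermediate
28 | 3-methoxy-2-methyl-3-oxopropanoic acid | COC(=O)C(C)C(=O)O | starting material
29 | methyl 3-chloro-2-methyl-3-oxopropanoate | COC(=O)C(C)C(Cl)=O | intermediate
30 | C9 alkylzinc iodide | CCCC(=O)O[C@@H](CCC(C)=C)[C@@]1(C)[C@H](C[Zn]I)[C@]2(C)O[C@@H]2C[C@H]1OC(C)=O | intermediate (not isolated)
31 | β-keto ester (methyl 2-methyl-3-oxobutanoate unit attached through C9; either configuration at the methyl-bearing carbon) | CCCC(=O)O[C@@H](CCC(C)=C)[C@@]1(C)[C@H](CC(=O)C(C)C(=O)OC)[C@]2(C)O[C@@H]2C[C@H]1OC(C)=O | intermediate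
32 | sodium Z-enolate of 31 | CCCC(=O)O[C@@H](CCC(C)=C)[C@@]1(C)[C@H](C/C([O-])=C(\C)C(=O)OC)[C@]2(C)O[C@@H]2C[C@H]1OC(C)=O.[Na+] | intermediate (not isolated)
33 | Z enol triflate (triflate on C8 cis to the ester) | CCCC(=O)O[C@@H](CCC(C)=C)[C@@]1(C)[C@H](C/C(OS(=O)(=O)C(F)(F)F)=C(\C)C(=O)OC)[C@]2(C)O[C@@H]2C[C@H]1OC(C)=O | intermediate
34 | acrolein | C=CC=O | starting material
35 | chromium alkoxide of the (7R)-γ-hydroxy enoate | CCCC(=O)O[C@@H](CCC(C)=C)[C@@]1(C)[C@H](C/C([C@H](O[Cr](Cl)Cl)C=C)=C(\C)C(=O)OC)[C@]2(C)O[C@@H]2C[C@H]1OC(C)=O | intermediate (not isolated)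
36 | seco-diene: (5R)-3-methyl-5-vinylfuran-2(5H)-on-4-ylmethyl group on C10; 3-methylbut-3-enyl on C2 | CCCC(=O)O[C@@H](CCC(C)=C)[C@@]1(C)[C@H](CC2=C(C)C(=O)O[C@@H]2C=C)[C@]3(C)O[C@@H]3C[C@H]1OC(C)=O | intermediate
37 | CNP0220791.1 (1R,2S,7R,10S,11S,12R,14R; 5Z) | CCCC(=O)O[C@H]1CC/C(C)=C\[C@H]2OC(=O)C(C)=C2C[C@@H]2[C@]3(C)O[C@@H]3C[C@@H](OC(C)=O)[C@@]12C | target

**Step count and risks**

Total step count: 22. Longest linear sequence: 20 steps (steps 1 to 4, 6 to 17 and 19 to 22).

Steps most likely to fail:

Step 8. The cycloaddition may be outrun by a 1,5-hydrogen shift of the diene, whose methyl group on C1 lies inside in the reactive s-cis form. It may also pass through the endo-tether transition state and give the cis-fused adduct with the wrong C10. The fallback is an ionic, stepwise annulation and sets out from ketone 12. LiN(SiMe3)2 in THF at -78 to 0 °C forms the cross-conjugated dienolate at C1, which adds to C10 of the vinyl sulfone (Michael addition, seven-membered ring). The α-sulfonyl carbanion so formed then adds to C12 of the regenerated enone (second Michael addition) to give the bicyclic ketone F1. Silylation of the bicyclic ketone F1 (TBSOTf, Et3N) returns to the route at 14.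

Step 22. Oligomerisation through the exposed vinyl group may outrun closure, because the flat butenolide holds C6 away from the hindered isopropenyl group; the E olefin may also form. The fallback closes the ring before the lactone exists and sets out from enol triflate 33. The coupling of step 21 is run and the chromium alkoxide 35 is silylated in the flask (Et3SiCl, imidazole) instead of lactonising, giving the open-chain triethylsilyl ether F2. Ring-closing metathesis of the triethylsilyl ether F2, which is more flexible and carries a bulky sp3 centre at C7, gives the ten-membered Z-enoate F3. Buffered n-Bu4NF/AcOH then removes the silyl group from the macrocyclic enoate F3 and the freed hydroxyl lactonises, which returns to the route at the target 37.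

Step 21. Facial selectivity in the addition of the alkenylchromium species to acrolein may be poor or reversed, since the sense of induction of this ligand class is empirical; a C7 epimer would result. The fallback sets C7 by ketone reduction and sets out from enol triflate 33. Carbonylative Stille coupling (CO, Bu3SnCH=CH2, Pd(PPh3)4, LiCl, THF, 50 °C) gives the cross-conjugated divinyl ketone F4. Corey–Bakshi–Shibata 1,2-reduction of the divinyl ketone F4 with the (S)-catalyst and catecholborane (fully substituted alkenyl carbon C8 as the large group, vinyl as the small one) should give the (7R)-hydroxy ester F5. The hydroxy ester F5 lactonises (PPTS) and returns to the route at 36.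

Further compounds
F1 | step 8 | bicyclic ketone (C14=O; phenylsulfonyl on C11; trans-fused dioxasilepane) | CC(=C)CC[C@@H]1O[Si](C(C)(C)C)(C(C)(C)C)OC[C@@H]2[C@@H](S(=O)(=O)c3ccccc3)CCC(=O)[C@@]12C
F2 | step 22 | open-chain (7R)-triethylsilyloxy Z-enoate diene | CCCC(=O)O[C@@H](CCC(C)=C)[C@@]1(C)[C@H](C/C([C@H](O[Si](CC)(CC)CC)C=C)=C(\C)C(=O)OC)[C@]2(C)O[C@@H]2C[C@H]1OC(C)=O
F3 | step 22 | ten-membered (5Z)-ring with (7R)-triethylsilyloxy group and exocyclic Z-enoate | CCCC(=O)O[C@H]1CC/C(C)=C\[C@@H](O[Si](CC)(CC)CC)/C(=C(/C)C(=O)OC)C[C@@H]2[C@]3(C)O[C@@H]3C[C@@H](OC(C)=O)[C@@]12C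
F4 | step 21 | cross-conjugated divinyl ketone (C7=O) | CCCC(=O)O[C@@H](CCC(C)=C)[C@@]1(C)[C@H](C/C(C(=O)C=C)=C(\C)C(=O)OC)[C@]2(C)O[C@@H]2C[C@H]1OC(C)=O
F5 | step 21 | (7R)-γ-hydroxy Z-enoate | CCCC(=O)O[C@@H](CCC(C)=C)[C@@]1(C)[C@H](C/C([C@H](O)C=C)=C(\C)C(=O)OC)[C@]2(C)O[C@@H]2C[C@H]1OC(C)=O
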